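Retrosynthetic overview
- Malabaricone C comes from its ring-B dimethyl ether by cleaving the two aryl methyl ethers with BBr3. This is the only protecting-group operation in the route.
- Key disconnection: the bond between the ketone carbon and the alpha-CH2 of the nonanone chain, giving 2,6-dihydroxybenzaldehyde and 1,2-dimethoxy-4-(oct-7-en-1-yl)benzene. In the forward sense this is a rhodium-catalysed linear hydroacylation that adds the formyl C–H across the terminal C=C. The acyl carbon reacts with reversed polarity, ring A is unprotected, and every atom of both partners is kept.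
- Enabling feature: the phenolic O–H on C2 of ring A (the 2,6-dihydroxyphenyl ring, with a twin O–H on C6) lies ortho to the acyl carbon. The phenoxide O, C2, C1 and the acyl carbon form a five-membered chelate with rhodium, which triggers C–H insertion and holds back decarbonylation.
- The alkene comes from 3,4-dimethoxyphenylmagnesium bromide and 8-bromooct-1-ene by copper-catalysed sp2–sp3 coupling. No ring is formed, since both benzene rings (A and B) are bought.

Key step: step 2

Remark: the target is achiral, so no stereocentre has to be set. Grignard reagent 1 is assumed to be bought as its commercial THF solution.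

Step 1
Reactants: 1 3,4-dimethoxyphenylmagnesium bromide; 2 8-bromooct-1-ene
Product: 3 1,2-dimethoxy-4-(oct-7-en-1-yl)benzene
Conditions: 1 (1.2 equiv), 2 (1.0 equiv), Li2CuCl4 (5 mol %), THF, 0 °C to rt, Ar; aq NH4Cl work-up
Reagents that add atoms: none
Why: In this copper-catalysed Kochi-type sp2–sp3 cross-coupling, transmetalation of the aryl Grignard reagent to copper gives an aryl cuprate that displaces the unhindered primary bromide, while the remote terminal alkene and the methyl ethers are inert to both organometallics.

Step 2
Reactants: 3 1,2-dimethoxy-4-(oct-7-en-1-yl)benzene; 4 2,6-dihydroxybenzaldehyde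
Product: 5 1-(2,6-dihydroxyphenyl)-9-(3,4-dimethoxyphenyl)nonan-1-one
Conditions: 4 (1.0 equiv), 3 (1.2 equiv), [Rh(cod)Cl]2 (2.5 mol %), (Ra,R,R)-SIPHOS-PE (spirobiindanediol phosphoramidite of bis(1-phenylethyl)amine, 5 mol %), K3PO4 (10 mol %), 1,2-dichloroethane, 70–80 °C, Ar
Reagents that add atoms: none
Why: Catalytic K3PO4 converts one of the two equivalent ortho-hydroxyls of 4 into a phenoxide that binds monovalent rhodium, so oxidative addition of the formyl C–H gives a five-membered O,C-chelated acyl hydride of trivalent rhodium, in which the normally electrophilic carbonyl carbon has become a metal-bound acyl ligand (polarity reversal) and the occupied coordination site disfavours decarbonylation. The terminal alkene of 3 then coordinates, hydride insertion places rhodium on the terminal CH2, reductive elimination forms the C(=O)–CH2 bond, and proton exchange with fresh 4 releases 5. The closest known reaction type is the rhodium/phosphoramidite-catalysed, phenoxide-directed intermolecular hydroacylation of unactivated 1-alkenes with salicylaldehydes, which includes 6-substituted and polyhydroxylated salicylaldehydes. No ring of the target is closed and no stereocentre is created; the only ring involved is the transient rhodacycle. The step needs linear rather than branched regioselectivity and no chain-walking of the alkene, and this should follow from reversible branched insertion combined with the bulk of the spiro phosphoramidite and of the 2,6-disubstituted acyl ligand, both of which favour the primary alkyl-rhodium and a fast reductive elimination. The local symmetry of ring A makes the choice of hydroxyl irrelevant, the second hydroxyl only donates a hydrogen bond to the acyl oxygen, and the veratrole ring of 3 has no group that competes for rhodium.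

Step 3
Reactants: 5 1-(2,6-dihydroxyphenyl)-9-(3,4-dimethoxyphenyl)nonan-1-one
Product: 6 malabaricone C, 1-(2,6-dihydroxyphenyl)-9-(3,4-dihydroxyphenyl)nonan-1-one
Conditions: BBr3 (6 equiv), CH2Cl2, −78 °C to rt, Ar; then degassed H2O, 0 °C
Reagents that add atoms: none
Why: In this Lewis-acid aryl methyl ether cleavage, boron coordinates each methoxy oxygen and bromide removes the methyl group by SN2, while the hydrogen-bonded 2,6-dihydroxyaryl ketone is only bound reversibly to boron and is released, like all aryloxyboron bonds, on aqueous work-up.

Compound list
1 | 3,4-dimethoxyphenylmagnesium bromide | COc1ccc([Mg]Br)cc1OC | starting material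
2 | 8-bromooct-1-ene | C=CCCCCCCBr | starting material
3 | 1,2-dimethoxy-4-(oct-7-en-1-yl)benzene | C=CCCCCCCc1ccc(OC)c(OC)c1 | intermediate
4 | 2,6-dihydroxybenzaldehyde | O=Cc1c(O)cccc1O | starting material
5 | 1-(2,6-dihydroxyphenyl)-9-(3,4-dimethoxyphenyl)nonan-1-one | O=C(CCCCCCCCc1ccc(OC)c(OC)c1)c1c(O)cccc1O | intermediate
6 | malabaricone C, 1-(2,6-dihydroxyphenyl)-9-(3,4-dihydroxyphenyl)nonan-1-one | O=C(CCCCCCCCc1ccc(O)c(O)c1)c1c(O)cccc1O | target

Total step count: 3. Longest linear sequence: 3 (steps 1, 2, 3).

Steps most likely to fail

Step 2. The acyl rhodium hydride may decarbonylate and deactivate the catalyst as a carbonyl complex. The double bond of 3 may migrate along the chain before coupling, linear selectivity may erode, or both phenoxides of 4 may bind rhodium and stall turnover. The fallback sets out from 3 and forms the same bond with classical polarity, an alkyl nucleophile attacking an acyl electrophile. Radical anti-Markovnikov hydrobromination of 3 (HBr, AIBN, toluene, 0 °C) would give 4-(8-bromooctyl)-1,2-dimethoxybenzene F1. Magnesium insertion in THF would give 8-(3,4-dimethoxyphenyl)octylmagnesium bromide F2. Acylation of F2 with commercial 2,6-dimethoxybenzoyl chloride (Fe(acac)3, 3 mol %, THF, −78 °C), where the two ortho-methoxy groups shield the ketone from over-addition, would give 1-(2,6-dimethoxyphenyl)-9-(3,4-dimethoxyphenyl)nonan-1-one F3. Cleavage of all four methyl ethers with excess BBr3 in CH2Cl2 comes back to the route at 6.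

Step 1. The aryl Grignard reagent may homocouple oxidatively to the biaryl, and the aryl copper species may displace the bromide too slowly, so that 2 is consumed by reduction or elimination. The fallback sets out from 2 and reverses the roles of the partners. LiCl-promoted zinc insertion (Zn dust, LiCl, THF, 50 °C) would give oct-7-en-1-ylzinc bromide F4. Negishi coupling of F4 with commercial 4-bromo-1,2-dimethoxybenzene (Pd(OAc)2, 2 mol %, SPhos, 4 mol %, THF, rt) comes back to the route at 3.

Step 3. The cleavage may stall after one methyl group, the liberated catechol may oxidise in air during work-up, or the HBr formed may cause acid-promoted side reactions. The fallback sets out from 2 and replaces Lewis-acid deprotection with neutral hydrogenolysis by changing the ring-B protecting group from the start. Commercial 4-bromo-1,2-bis(benzyloxy)benzene and Mg in THF would give 3,4-bis(benzyloxy)phenylmagnesium bromide F5. Coupling of F5 with 2 under Li2CuCl4 catalysis, as in step 1, would give 1,2-bis(benzyloxy)-4-(oct-7-en-1-yl)benzene F6. Hydroacylation of F6 with 4 under the conditions of step 2 would give 9-[3,4-bis(benzyloxy)phenyl]-1-(2,6-dihydroxyphenyl)nonan-1-one F7. Hydrogenolysis of F7 (H2, 1 atm, Pd/C, EtOAc, rt), which the strongly hydrogen-bonded aryl ketone should survive, comes back to the route at 6.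

Further compounds
F1 | step 2 | 4-(8-bromooctyl)-1,2-dimethoxybenzene | COc1ccc(CCCCCCCCBr)cc1OC
F2 | step 2 | 8-(3,4-dimethoxyphenyl)octylmagnesium bromide | COc1ccc(CCCCCCCC[Mg]Br)cc1OC
F3 | step 2 | 1-(2,6-dimethoxyphenyl)-9-(3,4-dimethoxyphenyl)nonan-1-one | COc1ccc(CCCCCCCCC(=O)c2c(OC)cccc2OC)cc1OC
F4 | step 1 | oct-7-en-1-ylzinc bromide | C=CCCCCCC[Zn]Br
F5 | step 3 | 3,4-bis(benzyloxy)phenylmagnesium bromide | Br[Mg]c1ccc(OCc2ccccc2)c(OCc2ccccc2)c1
F6 | step 3 | 1,2-bis(benzyloxy)-4-(oct-7-en-1-yl)benzene | C=CCCCCCCc1ccc(OCc2ccccc2)c(OCc2ccccc2)c1
F7 | step 3 | 9-[3,4-bis(benzyloxy)phenyl]-1-(2,6-dihydroxyphenyl)nonan-1-one | O=C(CCCCCCCCc1ccc(OCc2ccccc2)c(OCc2ccccc2)c1)c1c(O)cccc1O
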